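**Assumption:** the target SMILES has no stereocentre (the molecule is achiral), so no stereocontrol is needed. Commercial phloroacetophenone monohydrate is dried azeotropically before use. BF3·OEt2 and Amberlyst 15 act as promoters and are left out of the balanced equations.

**Retrosynthetic overview**
1. The pyranone C ring is closed last: C2 of the isoflavone comes from DMF, inserted into deoxybenzoin 9.
2. Deoxybenzoin 9 is cut at the CH2–aryl bond (C3–C1′ of the isoflavone). The ketone α-carbon is used as an electrophilic enolonium (from silyl enol ether 6 and an iodine(III) reagent) and attacks the C–H para to the free OH of phenol 4, so two normally nucleophilic carbons are joined.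
3. Enol ether 6 comes from phloroacetophenone by one-flask persilylation; phenol 4 comes from catechol and isoprene.
4. Ring order: dihydropyran ring of the B-ring unit first, A ring bought, pyranone C ring last.

**Route**

Step 1
Reactants: 1 catechol; 2 isoprene
Product: 4 2,2-dimethylchroman-8-ol, via 3-prenylcatechol 3 (not isolated)
Conditions: 1 (3 equiv), 2 (1 equiv), Amberlyst 15, THF–heptane, 65 °C; chromatography (the chroman is far less polar than the catechol by-products)
Reagents that add atoms: none
Why: Acid-catalysed Friedel–Crafts prenylation followed by intramolecular Markovnikov hydroalkoxylation (chroman annulation): the prenyl cation alkylates catechol ortho to one OH to give 3, whose neighbouring OH adds to the tertiary carbon to close the six-membered ether, while the para-prenylated isomer cannot cyclise and is removed as a polar catechol; no stereocentre is formed.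

Step 2
Reactants: 5 2',4',6'-trihydroxyacetophenone (phloroacetophenone)
Product: 6 tert-butyl({1-[2,4,6-tris(tert-butyldimethylsilyloxy)phenyl]ethenyl}oxy)dimethylsilane
Conditions: TBSOTf (4.5 equiv), Et3N (6 equiv), CH2Cl2, 0 °C → rt; filtration through Et3N-deactivated silica
Reagents that add atoms: tert-butyldimethylsilyl trifluoromethanesulfonate (TBSOTf), CC(C)(C)[Si](C)(C)OS(=O)(=O)C(F)(F)F
Why: Soft enolisation/silylation: TBSOTf/Et3N silylates the three phenols and converts the methyl ketone (its only enolisable position) into the TBS enol ether in one flask, giving a non-oxidisable, sterically shielded enolonium precursor.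

Step 3
Reactants: 6 tert-butyl({1-[2,4,6-tris(tert-butyldimethylsilyloxy)phenyl]ethenyl}oxy)dimethylsilane; 4 2,2-dimethylchroman-8-ol
Product: 9 2-(8-hydroxy-2,2-dimethylchroman-5-yl)-1-(2,4,6-trihydroxyphenyl)ethanone, via enolonium tosylate 7 (not isolated), via tris-TBS deoxybenzoin 8 (not isolated)
Conditions: PhI(OH)OTs (Koser's reagent, 1.0 equiv), BF3·OEt2 (1.5 equiv), CH2Cl2, −78 °C; add 6 (1.1 equiv), 10 min; add 4 (2.5 equiv), −78 → −20 °C; then MeOH, KHF2 (8 equiv), rt, same flask
Reagents that add atoms: none
Why: Proposed new method: enolonium (umpoled enolate) α-arylation, in which silyl enol ether 6 attacks BF3-activated Koser's reagent to give the α-(phenyl-λ3-iodanyl) ketone 7 with an electrophilic α-carbon, and the arene carbon para to the free OH of phenol 4 (C5, its most nucleophilic position) displaces iodobenzene at the unhindered CH2 in a Friedel–Crafts-type step and rearomatises to 8, the iodine(III) reagent being limiting so that no oxidant is left when the phenol is added and the bulky ortho-OTBS groups holding back 5-exo O-cyclisation to a coumaranone; the closest known reaction types are the Koser/BF3 enolonium α-arylation of ketone TMS enol ethers with indoles and other electron-rich (hetero)arenes and the para-selective Friedel–Crafts alkylation of guaiacol-type phenols, followed here by standard KHF2 cleavage of the aryl TBS ethers.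

Step 4
Reactants: 9 2-(8-hydroxy-2,2-dimethylchroman-5-yl)-1-(2,4,6-trihydroxyphenyl)ethanone
Product: 11 5,7-dihydroxy-3-(8-hydroxy-2,2-dimethylchroman-5-yl)-4H-chromen-4-one, via enaminone 10 (not isolated)
Conditions: BF3·OEt2 (6 equiv), DMF, rt → 50 °C; MsCl (3 equiv) in DMF, 50 → 90 °C, 2 h; aq. NaOAc work-up
Reagents that add atoms: N,N-dimethylformamide (DMF), CN(C)C=O
Why: Deoxybenzoin-to-isoflavone one-carbon annulation (Vilsmeier-type aminomethylenation of the BF3-chelated ketone with DMF/MsCl, then addition–elimination by the 2'-OH with loss of dimethylamine), the standard procedure for unprotected 5,7-dihydroxyisoflavones such as genistein; no stereocentre is involved.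

**Compound list**
1 | catechol (benzene-1,2-diol) | Oc1ccccc1O | starting material
2 | isoprene (2-methylbuta-1,3-diene) | C=CC(C)=C | starting material
3 | 3-(3-methylbut-2-en-1-yl)benzene-1,2-diol (3-prenylcatechol) | CC(C)=CCc1cccc(O)c1O | intermediate
4 | 2,2-dimethylchroman-8-ol (2,2-dimethyl-3,4-dihydro-2H-chromen-8-ol) | CC1(C)CCc2cccc(O)c2O1 | intermediate
5 | 2',4',6'-trihydroxyacetophenone (phloroacetophenone) | CC(=O)c1c(O)cc(O)cc1O | starting material
6 | tert-butyl({1-[2,4,6-tris(tert-butyldimethylsilyloxy)phenyl]ethenyl}oxy)dimethylsilane | C=C(O[Si](C)(C)C(C)(C)C)c1c(O[Si](C)(C)C(C)(C)C)cc(O[Si](C)(C)C(C)(C)C)cc1O[Si](C)(C)C(C)(C)C | intermediate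
7 | enolonium species, drawn as {2-oxo-2-[2,4,6-tris(tert-butyldimethylsilyloxy)phenyl]ethyl}(phenyl)iodonium tosylate | O=C(C[I+]c1ccccc1)c1c(O[Si](C)(C)C(C)(C)C)cc(O[Si](C)(C)C(C)(C)C)cc1O[Si](C)(C)C(C)(C)C.Cc1ccc(cc1)S(=O)(=O)[O-] | intermediate
8 | 2-(8-hydroxy-2,2-dimethylchroman-5-yl)-1-[2,4,6-tris(tert-butyldimethylsilyloxy)phenyl]ethanone | CC1(C)CCc2c(CC(=O)c3c(O[Si](C)(C)C(C)(C)C)cc(O[Si](C)(C)C(C)(C)C)cc3O[Si](C)(C)C(C)(C)C)ccc(O)c2O1 | intermediate
9 | 2-(8-hydroxy-2,2-dimethylchroman-5-yl)-1-(2,4,6-trihydroxyphenyl)ethanone | CC1(C)CCc2c(CC(=O)c3c(O)cc(O)cc3O)ccc(O)c2O1 | intermediate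
10 | 3-(dimethylamino)-2-(8-hydroxy-2,2-dimethylchroman-5-yl)-1-(2,4,6-trihydroxyphenyl)prop-2-en-1-one | CN(C)C=C(C(=O)c1c(O)cc(O)cc1O)c1ccc(O)c2OC(C)(C)CCc12 | intermediate
11 | 5,7-dihydroxy-3-(8-hydroxy-2,2-dimethylchroman-5-yl)-4H-chromen-4-one | CC1(C)CCc2c(-c3coc4cc(O)cc(O)c4c3=O)ccc(O)c2O1 | target

**Total step count:** 4 (steps 1 and 2 each make one fragment; steps 3 and 4 join and finish).
**Longest linear sequence:** 3 steps (5 → 6 → 9 → 11, or 1 → 4 → 9 → 11).

**Steps most likely to fail, with fallbacks**

Step 3 is the main risk. The enolonium may be taken by the phenol oxygen (giving an α-aryloxy ketone) or by C7/C6 of the arene, or the electron-rich aryl group of 7 may migrate. The fallback sets out from 4 (and uses 6) and comes back at 9. NBS in MeCN at 0 °C brominates 4 para to the OH to give 5-bromo-2,2-dimethylchroman-8-ol F1. TBSCl/imidazole in DMF gives [(5-bromo-2,2-dimethylchroman-8-yl)oxy](tert-butyl)dimethylsilane F2. Pd2(dba)3/P(t-Bu)3 with Bu3SnF in toluene at 85 °C couples F2 with silyl enol ether 6 (α-arylation through the tin enolate) to give 2-[8-(tert-butyldimethylsilyloxy)-2,2-dimethylchroman-5-yl]-1-[2,4,6-tris(tert-butyldimethylsilyloxy)phenyl]ethanone F3. KHF2 in MeOH then gives 9. Here the arene carbon is made the electrophile by the halogen, so the site is fixed and the ambident phenol is masked.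

Step 1 may give mainly para-prenylation of catechol and so a low yield of 4. The fallback sets out from 1 and comes back at 4 by way of 3. MOMCl/i-Pr2NEt in CH2Cl2 gives 1,2-bis(methoxymethoxy)benzene F4. Directed ortho-lithiation (n-BuLi, TMEDA, THF, 0 °C), transmetalation with CuBr·SMe2 and alkylation with prenyl bromide give 1,2-bis(methoxymethoxy)-3-(3-methylbut-2-en-1-yl)benzene F5. HCl in MeOH removes both MOM groups to give 3, and Amberlyst 15 in the same flask cyclises it to 4. The position is set by directed metalation and not by Friedel–Crafts selectivity.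

Step 2 may stop short of the hindered enol ether or give C-silylation. The fallback sets out from 5 and comes back at 6. TBSCl/imidazole in DMF at 40 °C silylates only the phenols to give 1-[2,4,6-tris(tert-butyldimethylsilyloxy)phenyl]ethanone F6. Irreversible deprotonation with KHMDS in THF at −78 °C and O-trapping of the potassium enolate with TBSCl gives 6. This replaces one-flask soft enolisation with a preformed-enolate route.

**Further compounds**
F1 | step 3 | 5-bromo-2,2-dimethylchroman-8-ol | CC1(C)CCc2c(Br)ccc(O)c2O1
F2 | step 3 | [(5-bromo-2,2-dimethylchroman-8-yl)oxy](tert-butyl)dimethylsilane | CC1(C)CCc2c(Br)ccc(O[Si](C)(C)C(C)(C)C)c2O1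
F3 | step 3 | 2-[8-(tert-butyldimethylsilyloxy)-2,2-dimethylchroman-5-yl]-1-[2,4,6-tris(tert-butyldimethylsilyloxy)phenyl]ethanone | CC1(C)CCc2c(CC(=O)c3c(O[Si](C)(C)C(C)(C)C)cc(O[Si](C)(C)C(C)(C)C)cc3O[Si](C)(C)C(C)(C)C)ccc(O[Si](C)(C)C(C)(C)C)c2O1
F4 | step 1 | 1,2-bis(methoxymethoxy)benzene | COCOc1ccccc1OCOC
F5 | step 1 | 1,2-bis(methoxymethoxy)-3-(3-methylbut-2-en-1-yl)benzene | COCOc1cccc(CC=C(C)C)c1OCOC
F6 | step 2 | 1-[2,4,6-tris(tert-butyldimethylsilyloxy)phenyl]ethanone | CC(=O)c1c(O[Si](C)(C)C(C)(C)C)cc(O[Si](C)(C)C(C)(C)C)cc1O[Si](C)(C)C(C)(C)C
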